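What part of the substrate has reacted after 8.0 s, when the flasks differ in their charge of coupling partner?

common to all: substrate 5.0 mM; initiator 25 µM; time 8.0 s
- zeta: coupling partner 9.00 mM
- theta: coupling partner 18.0 mM
- epsilon: coupling partner 36.0 mM

- part of the substrate that has reacted at the end, zeta
- part of the substrate that has reacted at the end, theta
- part of the substrate that has reacted at the end, epsilon
- what raising the concentration of coupling partner from its lowest to its highest value here does to the part of the substrate that has reacted (changes below 5 percentage points count as none) (no change / it rises / it falls)

    2 second chain carrier → ended chains B (k1 = 3 × 10⁶ M⁻¹ s⁻¹)
    substrate + initiating radical → capped initiator + first chain carrier (k2 = 7.84 × 10⁶ M⁻¹ s⁻¹)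
    coupling partner + by-product ⇌ idle adduct, settled at all times (K3 = 4530 M⁻¹)
    initiator → 2 initiating radical (k4 = 0.0157 s⁻¹)
    2 coupling partner → self-condensation product (k5 = 10.0 M⁻¹ s⁻¹)
    2 first chain carrier → ended chains A (k6 = 5.8 × 10⁶ M⁻¹ s⁻¹)
    coupling partner + first chain carrier → target + second chain carrier (k7 = 4.00 × 10⁵ M⁻¹ s⁻¹)
    first chain carrier → ended carrier (k8 = 0.675 s⁻¹)
    substrate + second chain carrier → by-product + first chain carrier (k9 = 7.76 × 10⁵ M⁻¹ s⁻¹)

- a species is counted by the substrate in it: one ended chains A counts as two
- amounts and yields of by-product count idle adduct too
- for a step with 2 of a species take k times the square, and two of it per event
- run time (zeta): 8.0 s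

Why count anything here? One pass round the chain, first chain carrier taking coupling partner and second chain carrier taking substrate, turns over one substrate and hands the carrier on, so passes are what we count.

How many carriers start? The initiator has a half-life of 44 s by its own step and gives two radicals per break, so 25 µM of it starts 5.90 µM of radicals in the run.

How many passes must each make? That charge of substrate asks 847 of each; call this count, the substrate charged over the radicals started in the run, the turnover demand.

And what does the chain offer? Radicals enter at 0.785 µM s⁻¹ at the start. Equal passing rates set [second chain carrier]/[first chain carrier], and pair termination must remove what enters. I leave out the first-order loss of first chain carrier, so my counts run high. Passes per radical at the starting charges, the kinetic chain length, come to 992 for zeta and 1670 for epsilon.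

So zeta, offered more passes than its demand, finishes? No, that count holds [substrate] and [coupling partner] at their charges. The first half-life of coupling partner by self-condensation alone is 5.56 s in zeta and 1.39 s in epsilon, both shorter than the run. At zeta's starting [coupling partner], nearly all by-product formed would bind a further coupling partner as idle adduct. I therefore commit to a direction: conversion rises with the charge, since the start count is larger in epsilon than in zeta, and I give no percentages.

The forecast gives 49%, 70% and 81%, and on the trend says: it rises, holding that “the gain is blunted because self-condensation strips it quickly at high charge”.

The simulation gives 47.4%, 66.4% and 77.1%, and on the trend: it rises, by 30 percentage points, so the forecast stands within its margins. Theta ended with 12.2% of its coupling partner free. Against the demand of 847, theta's radicals made on average 563 passes each. The forecast's 70% for theta does not carry over to theta's neighbour with 0.0062 mM of initiator, a quarter of theta's charge of it, which reached 34.3%. In that neighbour the demand is 3420, and each radical made on average 1170 passes, twice theta's count.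

The constants used here are those of an exercise, and the outcome is calculated.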